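**Retrosynthetic overview**

- Target 20 is a γ-butyrolactone (ring O1–C2(=O)–C3–C4–C5). C3, the α-carbon, carries the E-benzylidene CH to ring A (3-hydroxy-4,5-dimethoxyphenyl). C4, the β-carbon and only stereocenter (R), carries the CH2 to ring B (4-hydroxy-3-methoxyphenyl). Because these two exocyclic carbons sit on adjacent α and β ring carbons, both can be attached in one operation across the C3=C4 bond of a furan-2(5H)-one.
- Disconnections: C3=CH(ring A) to an aldol carbinol; C4–CH2(ring B) to a C4–C(dithiane) bond, the dithiane being an acyl-anion form of vanillin; C5H2 to a C5 menthyl acetal, the single control element.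
- Key union: lithiated dithiane 10, butenolide 4 and aldehyde 9 in one pot. Sulfur is then removed, the acetal is exchanged for CH2 while C3 is still sp3 (so that C4–H next to the transient aldehyde is not allylic), the carbinol is dehydrated, and the MOM groups are removed.
- Ring order: the lactone ring derives from the furan ring of furfural and is present throughout; the key step closes no ring; the lactone is opened and reclosed once in step 8. Both arene rings are bought.

Key step: step 6

Assumption: the carbinol carbon made in step 6 is carried as a mixture of both epimers through compounds 12 to 18, because step 9 turns it into an sp2 carbon; these compounds are written without a descriptor at that carbon.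

**Route**

Step 1
Reactants: 1 furfural
Product: 2 5-hydroxyfuran-2(5H)-one (racemic)
Conditions: O2, methylene blue (cat.), MeOH, visible light, rt
Reagents that add atoms: oxygen, O=O
Why: Dye-sensitised singlet-oxygen [4+2] cycloaddition to the furan (photooxygenation) should give an endoperoxide that methanol fragments with loss of the formyl carbon as methyl formate, leaving the hydroxybutenolide.

Step 2
Reactants: 2 5-hydroxyfuran-2(5H)-one; 3 (−)-menthol, (1R,2S,5R)-2-isopropyl-5-methylcyclohexanol
Product: 4 (5R)-5-[(1R,2S,5R)-menthyloxy]furan-2(5H)-one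
Conditions: TsOH (cat.), toluene, reflux (Dean–Stark); crystallisation from petroleum ether at −20 °C with acid re-equilibration of the mother liquor
Reagents that add atoms: none
Why: Acid-catalysed acetalisation of the pseudo-acid gives both C5 epimers, which interconvert under acid, so that crystallisation of the less soluble (5R) epimer should funnel the material to one diastereomer (crystallisation-induced asymmetric transformation), the menthyl group fixing C5 through crystal selection.

Step 3
Reactants: 5 vanillin
Product: 6 2-(4-hydroxy-3-methoxyphenyl)-1,3-dithiane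
Conditions: HS(CH2)3SH, BF3·OEt2 (cat.), CH2Cl2, 0 °C → rt
Reagents that add atoms: propane-1,3-dithiol, SCCCS
Why: Lewis acid-catalysed dithioacetalisation of the aldehyde, run on the free phenol because these conditions would strip a methoxymethyl ether if it were already in place.

Step 4
Reactants: 6 2-(4-hydroxy-3-methoxyphenyl)-1,3-dithiane
Product: 7 2-[3-methoxy-4-(methoxymethoxy)phenyl]-1,3-dithiane
Conditions: MOMCl, iPr2NEt, CH2Cl2, 0 °C → rt
Reagents that add atoms: chloromethyl methyl ether, COCCl
Why: Williamson-type O-alkylation of the phenol under amine base; the dithiane is inert, and the MOM ether will withstand the organolithium, nickel, hydroxide and amine steps that follow.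

Step 5
Reactants: 8 3-hydroxy-4,5-dimethoxybenzaldehyde
Product: 9 3,4-dimethoxy-5-(methoxymethoxy)benzaldehyde
Conditions: MOMCl, iPr2NEt, CH2Cl2, 0 °C → rt
Reagents that add atoms: chloromethyl methyl ether, COCCl
Why: Williamson-type O-alkylation of the phenol removes the acidic proton that would otherwise quench the enolate in step 6.

Step 6
Reactants: 7 2-[3-methoxy-4-(methoxymethoxy)phenyl]-1,3-dithiane; 4 (5R)-5-[(1R,2S,5R)-menthyloxy]furan-2(5H)-one; 9 3,4-dimethoxy-5-(methoxymethoxy)benzaldehyde
Product: 13 (3S,4R,5R)-3-{[3,4-dimethoxy-5-(methoxymethoxy)phenyl](hydroxy)methyl}-4-{2-[3-methoxy-4-(methoxymethoxy)phenyl]-1,3-dithian-2-yl}-5-[(1R,2S,5R)-menthyloxy]oxolan-2-one (all-trans ring; carbinol epimers), via lithiated dithiane 10 (not isolated), via lithium enolate 11 (not isolated), via lithium aldolate 12 (not isolated)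
Conditions: n-BuLi, THF, −78 °C; then 4, −78 °C; then 9, −78 °C; AcOH, −78 °C
Reagents that add atoms: none
Why: n-BuLi removes the doubly sulfur-stabilised benzylic proton of 7 to give carbanion 10, which adds 1,4 to C4 of butenolide 4; the lithium enolate 11 so formed adds through C3 to the carbonyl of the non-enolisable aldehyde 9, and the aldolate 12 is protonated cold to 13. The closest known reaction type is the tandem Michael addition–aldol trapping of 2-aryl-2-lithio-1,3-dithianes on 5-alkoxyfuran-2(5H)-ones, an established three-component entry to lignan lactones. No ring is closed; the two skeletal bonds C4–C(dithiane) and C3–C(carbinol) are made across the former C3=C4 bond. C4 is controlled by the C5 menthyloxy group, the carbanion entering the ring face anti to it, which turns (5R) into (4R); C3 is controlled by the new bulky dithianyl group at C4, the aldehyde approaching anti to it, so the ring is all-trans (C3 takes the descriptor S because the carbinol carbon outranks C4), while the carbinol carbon is left uncontrolled because step 9 removes it. The step needs 1,4 over 1,2 addition, secured by the soft, hindered, charge-delocalised carbanion, and deprotonation at the dithiane carbon over ortho-lithiation next to the OMOM group, secured by the much higher acidity of that C–H at −78 °C; quenching with AcOH at −78 °C guards against retro-aldol.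

Step 7
Reactants: 13 the dithiane aldol adduct
Product: 14 (3S,4R,5R)-3-{[3,4-dimethoxy-5-(methoxymethoxy)phenyl](hydroxy)methyl}-4-[3-methoxy-4-(methoxymethoxy)benzyl]-5-[(1R,2S,5R)-menthyloxy]oxolan-2-one (carbinol epimers)
Conditions: Raney Ni (W-2), EtOH/THF, rt
Reagents that add atoms: none
Why: Raney nickel hydrogenolysis of both C–S bonds (Mozingo-type desulfurisation) should turn the dithiane carbon into the benzylic CH2 of ring B without touching a stereocenter; the acetal, the lactone and the MOM ethers are stable to the neutral conditions, and room temperature is chosen to spare the benzylic hydroxyl.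

Step 8
Reactants: 14 the desulfurised menthyloxy lactone
Product: 17 (3S,4R)-3-{[3,4-dimethoxy-5-(methoxymethoxy)phenyl](hydroxy)methyl}-4-[3-methoxy-4-(methoxymethoxy)benzyl]oxolan-2-one (trans; carbinol epimers), via potassium formyl carboxylate 15 (not isolated), via potassium hydroxy carboxylate 16 (not isolated)
Conditions: NaBH4, KOH, EtOH/H2O, 0 °C → rt; then 1 M HCl to pH 3, 0 °C → rt
Reagents that add atoms: none
Why: Saponification of the acylal-type lactone releases menthol and unmasks C5 as an aldehyde, which NaBH4 reduces at once (aldehyde reduction), and mild acidification recloses the γ-lactone through the new primary alcohol (lactonisation); this is done before the alkene exists so that C4–H next to the transient aldehyde is an ordinary, slowly enolising α-proton, and C4 should stay (R).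

Step 9
Reactants: 17 the hydroxybenzyl lactone
Product: 19 (3E,4R)-3-[3,4-dimethoxy-5-(methoxymethoxy)benzylidene]-4-[3-methoxy-4-(methoxymethoxy)benzyl]oxolan-2-one, via benzylic mesylate 18 (not isolated)
Conditions: MsCl, Et3N, CH2Cl2, 0 °C; then DBU, rt, dark
Reagents that add atoms: none
Why: Mesylation followed by DBU-mediated E1cB elimination through the lactone enolate should make both carbinol epimers converge on the more stable E alkene (aryl anti to the lactone carbonyl), and C4 is not at risk because its proton is cross-conjugated and not acidified by the carbonyl.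

Step 10
Reactants: 19 the bis-MOM arylidene lactone
Product: 20 (3E,4R)-3-(3-hydroxy-4,5-dimethoxybenzylidene)-4-(4-hydroxy-3-methoxybenzyl)oxolan-2-one (target)
Conditions: HCl (conc., cat.), MeOH, 40 °C, dark
Reagents that add atoms: none
Why: Acid-catalysed acetal methanolysis should remove both MOM groups; dilute acid is used so that the conjugated lactone, the E alkene and C4 are left alone and no Friedel–Crafts closure onto ring B sets in.

**Compound list**

1 | furfural | O=Cc1ccco1 | starting material
2 | 5-hydroxyfuran-2(5H)-one (racemic) | OC1OC(=O)C=C1 | intermediate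
3 | (−)-menthol, (1R,2S,5R)-2-isopropyl-5-methylcyclohexanol | C[C@@H]1CC[C@H]([C@@H](C1)O)C(C)C | starting material
4 | (5R)-5-[(1R,2S,5R)-menthyloxy]furan-2(5H)-one | C[C@@H]1CC[C@H]([C@@H](C1)O[C@@H]1OC(=O)C=C1)C(C)C | intermediate
5 | vanillin | COc1cc(C=O)ccc1O | starting material
6 | 2-(4-hydroxy-3-methoxyphenyl)-1,3-dithiane | COc1cc(C2SCCCS2)ccc1O | intermediate
7 | 2-[3-methoxy-4-(methoxymethoxy)phenyl]-1,3-dithiane | COCOc1ccc(C2SCCCS2)cc1OC | intermediate
8 | 3-hydroxy-4,5-dimethoxybenzaldehyde | COc1cc(C=O)cc(O)c1OC | starting material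
9 | 3,4-dimethoxy-5-(methoxymethoxy)benzaldehyde | COCOc1cc(C=O)cc(OC)c1OC | intermediate
10 | 2-lithio-2-[3-methoxy-4-(methoxymethoxy)phenyl]-1,3-dithiane | [Li]C1(SCCCS1)c1ccc(OCOC)c(OC)c1 | intermediate
11 | lithium (4R,5R)-5-[(1R,2S,5R)-menthyloxy]-4-{2-[3-methoxy-4-(methoxymethoxy)phenyl]-1,3-dithian-2-yl}-4,5-dihydrofuran-2-olate | C[C@@H]1CC[C@H]([C@@H](C1)O[C@@H]1OC(O[Li])=C[C@H]1C1(c2ccc(OCOC)c(OC)c2)SCCCS1)C(C)C | intermediate
12 | lithium alkoxide of 13 (aldolate at the carbinol oxygen; carbinol epimers) | C[C@@H]1CC[C@H]([C@@H](C1)O[C@@H]1OC(=O)[C@H](C(O[Li])c2cc(OCOC)c(OC)c(OC)c2)[C@H]1C1(c2ccc(OCOC)c(OC)c2)SCCCS1)C(C)C | intermediate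
13 | (3S,4R,5R)-3-{[3,4-dimethoxy-5-(methoxymethoxy)phenyl](hydroxy)methyl}-4-{2-[3-methoxy-4-(methoxymethoxy)phenyl]-1,3-dithian-2-yl}-5-[(1R,2S,5R)-menthyloxy]oxolan-2-one (all-trans ring; carbinol epimers) | C[C@@H]1CC[C@H]([C@@H](C1)O[C@@H]1OC(=O)[C@H](C(O)c2cc(OCOC)c(OC)c(OC)c2)[C@H]1C1(c2ccc(OCOC)c(OC)c2)SCCCS1)C(C)C | intermediate
14 | (3S,4R,5R)-3-{[3,4-dimethoxy-5-(methoxymethoxy)phenyl](hydroxy)methyl}-4-[3-methoxy-4-(methoxymethoxy)benzyl]-5-[(1R,2S,5R)-menthyloxy]oxolan-2-one (carbinol epimers) | C[C@@H]1CC[C@H]([C@@H](C1)O[C@@H]1OC(=O)[C@H](C(O)c2cc(OCOC)c(OC)c(OC)c2)[C@H]1Cc3ccc(OCOC)c(OC)c3)C(C)C | intermediate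
15 | potassium (2S,3R)-2-{[3,4-dimethoxy-5-(methoxymethoxy)phenyl](hydroxy)methyl}-3-formyl-4-[3-methoxy-4-(methoxymethoxy)phenyl]butanoate (carbinol epimers) | [K+].[O-]C(=O)[C@H](C(O)c1cc(OCOC)c(OC)c(OC)c1)[C@H](C=O)Cc1ccc(OCOC)c(OC)c1 | intermediate
16 | potassium (2S,3R)-2-{[3,4-dimethoxy-5-(methoxymethoxy)phenyl](hydroxy)methyl}-3-(hydroxymethyl)-4-[3-methoxy-4-(methoxymethoxy)phenyl]butanoate (carbinol epimers) | [K+].[O-]C(=O)[C@H](C(O)c1cc(OCOC)c(OC)c(OC)c1)[C@H](CO)Cc1ccc(OCOC)c(OC)c1 | intermediate
17 | (3S,4R)-3-{[3,4-dimethoxy-5-(methoxymethoxy)phenyl](hydroxy)methyl}-4-[3-methoxy-4-(methoxymethoxy)benzyl]oxolan-2-one (trans; carbinol epimers) | C1OC(=O)[C@H](C(O)c2cc(OCOC)c(OC)c(OC)c2)[C@H]1Cc3ccc(OCOC)c(OC)c3 | intermediate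
18 | [3,4-dimethoxy-5-(methoxymethoxy)phenyl]{(3S,4R)-4-[3-methoxy-4-(methoxymethoxy)benzyl]-2-oxooxolan-3-yl}methyl methanesulfonate (carbinol epimers) | C1OC(=O)[C@H](C(OS(C)(=O)=O)c2cc(OCOC)c(OC)c(OC)c2)[C@H]1Cc3ccc(OCOC)c(OC)c3 | intermediate
19 | (3E,4R)-3-[3,4-dimethoxy-5-(methoxymethoxy)benzylidene]-4-[3-methoxy-4-(methoxymethoxy)benzyl]oxolan-2-one | COc1cc(C[C@H]2COC(=O)/C2=C/c2cc(OCOC)c(OC)c(OC)c2)ccc1OCOC | intermediate
20 | (3E,4R)-3-(3-hydroxy-4,5-dimethoxybenzylidene)-4-(4-hydroxy-3-methoxybenzyl)oxolan-2-one | COc1cc(C[C@H]2COC(=O)/C2=C/c2cc(O)c(OC)c(OC)c2)ccc1O | target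

**Step count**

Total steps: 10. Longest linear sequence: 7 steps (steps 1, 2, 6, 7, 8, 9, 10 from furfural; equally steps 3, 4, 6, 7, 8, 9, 10 from vanillin).

**Steps most likely to fail**

Step 6. The capture of the hindered enolate 11 by the aldehyde may be incomplete, or the aldolate may revert on the way to the quench, so that mainly the simple conjugate adduct is obtained. The fallback separates the two bond formations and builds the ring A arm on the finished lactone. It sets out from 7 and 4: the conjugate addition alone is run and the enolate is protonated with NH4Cl to give (4R,5R)-4-{2-[3-methoxy-4-(methoxymethoxy)phenyl]-1,3-dithian-2-yl}-5-[(1R,2S,5R)-menthyloxy]oxolan-2-one F1. Raney Ni in EtOH then gives (4R,5R)-4-[3-methoxy-4-(methoxymethoxy)benzyl]-5-[(1R,2S,5R)-menthyloxy]oxolan-2-one F2. NaBH4/KOH followed by acid gives (4R)-4-[3-methoxy-4-(methoxymethoxy)benzyl]oxolan-2-one F3. Its lithium enolate (LiN(iPr)2, THF, −78 °C) is expected to add to aldehyde 9 anti to the C4 benzyl group, and the route is rejoined at 17.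

Step 7. The nickel surface may hydrogenolyse the electron-rich benzylic C–OH bond along with the C–S bonds, which would remove the handle needed for the alkene. The fallback replaces surface hydrogenolysis by a radical chain: 13 is heated with Bu3SnH and AIBN in toluene at reflux. Stannyl radicals cleave the two benzylic C–S bonds one after the other and cannot touch the alcohol, and the route is rejoined at 14. This fallback makes no new compound (F0).

Step 8. Under hydroxide the free carbinol may undergo retro-aldol loss of the ring A arm before the lactone is saponified, or on acidification the benzylic alcohol may close onto the new primary alcohol to give a tetrahydrofuran. The fallback masks the carbinol first. It sets out from 14: TBSCl, imidazole and DMF should give (3S,4R,5R)-3-{(tert-butyldimethylsilyloxy)[3,4-dimethoxy-5-(methoxymethoxy)phenyl]methyl}-4-[3-methoxy-4-(methoxymethoxy)benzyl]-5-[(1R,2S,5R)-menthyloxy]oxolan-2-one F4. NaBH4/KOH and then acid give (3S,4R)-3-{(tert-butyldimethylsilyloxy)[3,4-dimethoxy-5-(methoxymethoxy)phenyl]methyl}-4-[3-methoxy-4-(methoxymethoxy)benzyl]oxolan-2-one F5. TBAF buffered with AcOH in THF at 0 °C frees the alcohol, and the route is rejoined at 17.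

**Further compounds**

F1 | step 6 | (4R,5R)-4-{2-[3-methoxy-4-(methoxymethoxy)phenyl]-1,3-dithian-2-yl}-5-[(1R,2S,5R)-menthyloxy]oxolan-2-one | C[C@@H]1CC[C@H]([C@@H](C1)O[C@@H]1OC(=O)C[C@H]1C1(c2ccc(OCOC)c(OC)c2)SCCCS1)C(C)C
F2 | step 6 | (4R,5R)-4-[3-methoxy-4-(methoxymethoxy)benzyl]-5-[(1R,2S,5R)-menthyloxy]oxolan-2-one | C[C@@H]1CC[C@H]([C@@H](C1)O[C@@H]1OC(=O)C[C@H]1Cc1ccc(OCOC)c(OC)c1)C(C)C
F3 | step 6 | (4R)-4-[3-methoxy-4-(methoxymethoxy)benzyl]oxolan-2-one | C1OC(=O)C[C@H]1Cc1ccc(OCOC)c(OC)c1
F0 | step 7 | none | none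
F4 | step 8 | (3S,4R,5R)-3-{(tert-butyldimethylsilyloxy)[3,4-dimethoxy-5-(methoxymethoxy)phenyl]methyl}-4-[3-methoxy-4-(methoxymethoxy)benzyl]-5-[(1R,2S,5R)-menthyloxy]oxolan-2-one (carbinol epimers) | C[C@@H]1CC[C@H]([C@@H](C1)O[C@@H]1OC(=O)[C@H](C(O[Si](C)(C)C(C)(C)C)c2cc(OCOC)c(OC)c(OC)c2)[C@H]1Cc3ccc(OCOC)c(OC)c3)C(C)C
F5 | step 8 | (3S,4R)-3-{(tert-butyldimethylsilyloxy)[3,4-dimethoxy-5-(methoxymethoxy)phenyl]methyl}-4-[3-methoxy-4-(methoxymethoxy)benzyl]oxolan-2-one (carbinol epimers) | C1OC(=O)[C@H](C(O[Si](C)(C)C(C)(C)C)c2cc(OCOC)c(OC)c(OC)c2)[C@H]1Cc3ccc(OCOC)c(OC)c3
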